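**Assumption:** the chain is numbered pentyl C1–C5, ring carbons C6–C9 (oxygen bridges C6 and C9), carbinol C10, vinyl C18–C19; the SMILES then reads (6S,7S,9R,10R), i.e. (2S,3S,5R)-5-[(1R)-1-hydroxydec-9-en-1-yl]-2-pentyloxolan-3-yl octadecanoate.

## Retrosynthetic overview
1. Target ⇒ desilylation of the O7 stearate whose O10 is a TBS ether; O10 is protected from the start, so only O7 is free when the ester is put on.
2. The single ring (the tetrahydrofuran) is formed once, late: O9 displaces chloride at C6 with inversion in an acyclic 6-chloro-7,9-diol.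
3. Chlorodiol ⇒ 1,3-syn reduction of a β-hydroxy ketone; the C7–C8 bond ⇒ intermolecular lithium aldol of a C8–C19 methyl ketone with (R)-2-chloroheptanal (C1–C7).
4. Methyl ketone ⇒ undec-10-enoyl chloride by auxiliary-controlled α-hydroxylation (sets C10), Weinreb amide and MeMgBr; chloroaldehyde ⇒ heptanal by organocatalytic α-chlorination.

## Route

Step 1
Reactants: 1 (4R)-4-benzyloxazolidin-2-one; 2 undec-10-enoyl chloride
Product: 4 (4R)-4-benzyl-3-(undec-10-enoyl)oxazolidin-2-one, via N-lithio oxazolidinone 3 (not isolated)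
Conditions: n-BuLi (1.0 equiv), THF, −78 °C; then 2, −78 → 0 °C
Reagents that add atoms: none
Why: N-acylation of the lithiated Evans auxiliary by an acid chloride is fast and clean, and no stereocentre is formed.

Step 2
Reactants: 4
Product: 6 (4R)-4-benzyl-3-[(2R)-2-hydroxyundec-10-enoyl]oxazolidin-2-one, via sodium Z-enolate 5 (not isolated)
Conditions: NaN(SiMe3)2 (1.1 equiv), THF, −78 °C; 3-phenyl-2-(phenylsulfonyl)oxaziridine (1.4 equiv), −78 °C; AcOH quench
Reagents that add atoms: 3-phenyl-2-(phenylsulfonyl)oxaziridine (Davis oxaziridine), O=S(=O)(c1ccccc1)N1OC1c1ccccc1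
Why: Evans–Davis enolate hydroxylation, in which the chelated sodium Z-enolate is oxidised on the face opposite the benzyl group of the (R)-auxiliary, giving the (2R)-alcohol (future C10); the minor diastereomer is removed by chromatography.

Step 3
Reactants: 6
Product: 7 (2R)-2-hydroxy-N-methoxy-N-methylundec-10-enamide
Conditions: MeNHOMe·HCl (3 equiv), AlMe3 (3 equiv), CH2Cl2, −10 °C → rt; cold 0.5 M aq. HCl work-up (1 recovered)
Reagents that add atoms: N,O-dimethylhydroxylamine hydrochloride, CNOC.Cl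
Why: Weinreb aminolysis with the aluminium amide attacks the exocyclic imide carbonyl (assisted by the aluminium alkoxide of the free α-hydroxyl), releasing the auxiliary without epimerisation.

Step 4
Reactants: 7
Product: 8 (2R)-2-[(tert-butyldimethylsilyl)oxy]-N-methoxy-N-methylundec-10-enamide
Conditions: TBSCl (1.3 equiv), imidazole (2.5 equiv), DMF, rt
Reagents that add atoms: tert-butyldimethylsilyl chloride (TBSCl), CC(C)(C)[Si](C)(C)Cl
Why: Standard imidazole-promoted silylation masks O10, so that later only O7 and O9 can react; the stereocentre is untouched.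

Step 5
Reactants: 8
Product: 10 (3R)-3-[(tert-butyldimethylsilyl)oxy]dodec-11-en-2-one, via bromomagnesium hemiaminal chelate 9 (not isolated)
Conditions: MeMgBr (2 equiv), THF, 0 °C; sat. aq. NH4Cl
Reagents that add atoms: methylmagnesium bromide, C[Mg]Br
Why: Weinreb ketone synthesis, where the stable magnesium chelate prevents over-addition and collapses to the methyl ketone only on work-up, leaving the α-silyloxy centre intact.

Step 6
Reactants: 11 heptanal
Product: 12 (2R)-2-chloroheptanal
Conditions: (5R)-5-benzyl-2,2,3-trimethylimidazolidin-4-one trifluoroacetate (5 mol %), 2,3,4,5,6,6-hexachlorocyclohexa-2,4-dien-1-one (1.2 equiv), acetone, −30 °C; pentane, cold filtration through a short silica pad; used at once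
Reagents that add atoms: 2,3,4,5,6,6-hexachlorocyclohexa-2,4-dien-1-one, O=C1C(Cl)=C(Cl)C(Cl)=C(Cl)C1(Cl)Cl
Why: Enamine-organocatalytic α-chlorination, in which the E-enamine is chlorinated on the face anti to the catalyst benzyl group, which for the (5R)-catalyst gives the (R)-chloride (about 90% ee expected).

Step 7
Reactants: 10 (3R)-3-[(tert-butyldimethylsilyl)oxy]dodec-11-en-2-one; 12 (2R)-2-chloroheptanal
Product: 14 (6R,7S,10R)-10-[(tert-butyldimethylsilyl)oxy]-6-chloro-7-hydroxynonadec-18-en-9-one, via terminal lithium enolate 13 (not isolated)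
Conditions: LiN(i-Pr)2 (1.05 equiv), THF, −78 °C, 40 min; 12 (1.3 equiv), −78 °C, 30 min; AcOH/THF quench at −78 °C
Reagents that add atoms: none
Why: Intermolecular lithium aldol addition: kinetic deprotonation occurs at the methyl group and the enolate adds to the α-chloroaldehyde anti to the C–Cl bond (Cornforth/polar Felkin–Anh control), giving the 1,2-anti chlorohydrin (7S) and forming the C7–C8 bond.

Step 8
Reactants: 14
Product: 16 (6R,7S,9R,10R)-10-[(tert-butyldimethylsilyl)oxy]-6-chlorononadec-18-ene-7,9-diol, via O7-diethylboryl chelate 15 (not isolated)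
Conditions: Et2BOMe (1.2 equiv), THF/MeOH 4:1, −78 °C; NaBH4 (1.2 equiv), −78 °C, 3 h; AcOH; repeated MeOH co-evaporation (no basic peroxide work-up)
Reagents that add atoms: none
Why: Narasaka–Prasad reduction, where external hydride attack on the six-membered boron chelate gives the 1,3-syn diol (9R); the Felkin–Anh preference of the adjacent silyloxy centre (9,10-syn) points the same way.

Step 9
Reactants: 16
Product: 17 (2S,3S,5R)-5-[(1R)-1-[(tert-butyldimethylsilyl)oxy]dec-9-en-1-yl]-2-pentyloxolan-3-ol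
Conditions: AgOSO2CF3 (1.5 equiv), Ag2O (1.5 equiv), THF, rt → 40 °C, dark
Reagents that add atoms: none
Why: Silver-assisted intramolecular Williamson-type etherification (5-exo-tet SN2), in which O9 displaces chloride with inversion at C6 to give (6S) with pentyl cis to O7; Ag2O keeps the medium neutral so the TBS ether survives, and the blocked O10 cannot form a tetrahydropyran.

Step 10
Reactants: 17 (2S,3S,5R)-5-[(1R)-1-[(tert-butyldimethylsilyl)oxy]dec-9-en-1-yl]-2-pentyloxolan-3-ol; 18 octadecanoyl chloride (stearoyl chloride)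
Product: 19 (2S,3S,5R)-5-[(1R)-1-[(tert-butyldimethylsilyl)oxy]dec-9-en-1-yl]-2-pentyloxolan-3-yl octadecanoate
Conditions: Et3N (3 equiv), 4-(dimethylamino)pyridine (0.2 equiv), CH2Cl2, 0 °C → rt
Reagents that add atoms: none
Why: Nucleophilic-catalysed acylation (acyl transfer via the acylpyridinium) of the only free hydroxyl, with retention at C7.

Step 11
Reactants: 19
Product: 20 (2S,3S,5R)-5-[(1R)-1-hydroxydec-9-en-1-yl]-2-pentyloxolan-3-yl octadecanoate
Conditions: HF·pyridine, pyridine, THF, 0 °C → rt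
Reagents that add atoms: none
Why: Fluoride-mediated desilylation under buffered, mildly acidic conditions cleaves the secondary TBS ether while the ester and terminal alkene are inert and acyl migration to O10 (trans across the ring) is not expected.

## Compound list
1 | (4R)-4-benzyloxazolidin-2-one | O=C1N[C@H](Cc2ccccc2)CO1 | starting material
2 | undec-10-enoyl chloride | C=CCCCCCCCCC(Cl)=O | starting material
3 | N-lithio (4R)-4-benzyloxazolidin-2-one (not isolated) | [Li]N1[C@H](Cc2ccccc2)COC1=O | intermediate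
4 | (4R)-4-benzyl-3-(undec-10-enoyl)oxazolidin-2-one | C=CCCCCCCCCC(=O)N1[C@H](Cc2ccccc2)COC1=O | intermediate
5 | sodium (Z)-enolate of 4 (not isolated) | C=CCCCCCCC/C=C(\[O-])N1[C@H](Cc2ccccc2)COC1=O.[Na+] | intermediate
6 | (4R)-4-benzyl-3-[(2R)-2-hydroxyundec-10-enoyl]oxazolidin-2-one | C=CCCCCCCC[C@@H](O)C(=O)N1[C@H](Cc2ccccc2)COC1=O | intermediate
7 | (2R)-2-hydroxy-N-methoxy-N-methylundec-10-enamide | C=CCCCCCCC[C@@H](O)C(=O)N(C)OC | intermediate
8 | (2R)-2-[(tert-butyldimethylsilyl)oxy]-N-methoxy-N-methylundec-10-enamide | C=CCCCCCCC[C@@H](O[Si](C)(C)C(C)(C)C)C(=O)N(C)OC | intermediate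
9 | bromomagnesium hemiaminal adduct of 8 with MeMgBr (not isolated) | C=CCCCCCCC[C@@H](O[Si](C)(C)C(C)(C)C)C(C)(O[Mg]Br)N(C)OC | intermediate
10 | (3R)-3-[(tert-butyldimethylsilyl)oxy]dodec-11-en-2-one | C=CCCCCCCC[C@@H](O[Si](C)(C)C(C)(C)C)C(C)=O | intermediate
11 | heptanal | CCCCCCC=O | starting material
12 | (2R)-2-chloroheptanal | CCCCC[C@@H](Cl)C=O | intermediate
13 | lithium (3R)-3-[(tert-butyldimethylsilyl)oxy]dodeca-1,11-dien-2-olate (not isolated) | C=CCCCCCCC[C@@H](O[Si](C)(C)C(C)(C)C)C(=C)O[Li] | intermediate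
14 | (6R,7S,10R)-10-[(tert-butyldimethylsilyl)oxy]-6-chloro-7-hydroxynonadec-18-en-9-one | CCCCC[C@@H](Cl)[C@@H](O)CC(=O)[C@@H](CCCCCCCC=C)O[Si](C)(C)C(C)(C)C | intermediate
15 | O7-diethylboryl chelate of 14 (not isolated) | CCCCC[C@@H](Cl)[C@@H](OB(CC)CC)CC(=O)[C@@H](CCCCCCCC=C)O[Si](C)(C)C(C)(C)C | intermediate
16 | (6R,7S,9R,10R)-10-[(tert-butyldimethylsilyl)oxy]-6-chlorononadec-18-ene-7,9-diol | CCCCC[C@@H](Cl)[C@@H](O)C[C@@H](O)[C@@H](CCCCCCCC=C)O[Si](C)(C)C(C)(C)C | intermediate
17 | (2S,3S,5R)-5-[(1R)-1-[(tert-butyldimethylsilyl)oxy]dec-9-en-1-yl]-2-pentyloxolan-3-ol | C=CCCCCCCC[C@@H](O[Si](C)(C)C(C)(C)C)[C@H]1C[C@H](O)[C@H](CCCCC)O1 | intermediate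
18 | octadecanoyl chloride (stearoyl chloride) | CCCCCCCCCCCCCCCCCC(Cl)=O | starting material
19 | (2S,3S,5R)-5-[(1R)-1-[(tert-butyldimethylsilyl)oxy]dec-9-en-1-yl]-2-pentyloxolan-3-yl octadecanoate | C=CCCCCCCC[C@@H](O[Si](C)(C)C(C)(C)C)[C@H]1C[C@H](OC(=O)CCCCCCCCCCCCCCCCC)[C@H](CCCCC)O1 | intermediate
20 | (2S,3S,5R)-5-[(1R)-1-hydroxydec-9-en-1-yl]-2-pentyloxolan-3-yl octadecanoate | C=CCCCCCCC[C@@H](O)[C@H]1C[C@H](OC(=O)CCCCCCCCCCCCCCCCC)[C@H](CCCCC)O1 | target

## Step count and risks
Total steps: 11. Longest linear sequence: 10 (steps 1–5, then 7–11); step 6 is a one-step side branch.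

**Step 6** is risky because 12 is volatile and configurationally labile, and its ee is capped by the catalyst. The fallback replaces organocatalysis by auxiliary control; it sets out from 1 and comes back at 12. Acylation of 1 with commercial heptanoyl chloride (n-BuLi, THF, −78 °C) gives (4R)-4-benzyl-3-heptanoyloxazolidin-2-one F1. Its dibutylboron enolate (Bu2BOSO2CF3, i-Pr2NEt, CH2Cl2, −78 → 0 °C) is chlorinated with N-chlorosuccinimide at −78 °C on the face anti to the benzyl group, giving (4R)-4-benzyl-3-[(2R)-2-chloroheptanoyl]oxazolidin-2-one F2. The diastereomers of F2 are separable, so optical purity no longer depends on a catalyst. NaBH4 in THF/H2O at 0 °C removes the auxiliary reductively to give the storable (2R)-2-chloroheptan-1-ol F3. Dess–Martin periodinane with NaHCO3 in CH2Cl2 at 0 °C, run just before the aldol, returns to 12.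

**Step 7** is risky because of the anti/syn ratio, possible enolate equilibration toward the silyloxy-bearing carbon, and retro-aldol on warming. The fallback is a Lewis-acid Mukaiyama aldol in place of the lithium enolate; it sets out from 10 and comes back at 14. Kinetic trapping (LiN(i-Pr)2, Me3SiCl, THF, −78 °C) gives the isolable (3R)-3-[(tert-butyldimethylsilyl)oxy]-2-[(trimethylsilyl)oxy]dodeca-1,11-diene F4, whose regiochemistry can be checked before use. Addition of F4 to 12 with BF3·OEt2 in CH2Cl2 at −78 °C proceeds through an open transition state with the same Cornforth/Felkin–Anh preference and gives 14 after aqueous work-up.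

**Step 9** is risky because O7 can compete to form the 6,7-epoxide, and the ionisation may be sluggish. The fallback blocks O7 first; it sets out from 14 and comes back at 17. Silylation (Et3SiOSO2CF3, 2,6-lutidine, CH2Cl2, −78 °C) gives (6R,7S,10R)-10-[(tert-butyldimethylsilyl)oxy]-6-chloro-7-[(triethylsilyl)oxy]nonadec-18-en-9-one F5. Felkin–Anh reduction directed by the C10 silyloxy group (LiBH(s-Bu)3, THF, −78 °C, non-oxidative work-up) gives (6R,7S,9R,10R)-10-[(tert-butyldimethylsilyl)oxy]-6-chloro-7-[(triethylsilyl)oxy]nonadec-18-en-9-ol F6, in which O9 is the only free hydroxyl. Cyclisation with AgOSO2CF3/Ag2O in THF gives (2S,3S,5R)-5-[(1R)-1-[(tert-butyldimethylsilyl)oxy]dec-9-en-1-yl]-2-pentyl-3-[(triethylsilyl)oxy]oxolane F7. Selective removal of the triethylsilyl group (pyridinium p-toluenesulfonate, MeOH/CH2Cl2, 0 °C) leaves the TBS ether and returns to 17.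

Further compounds
F1 | step 6 | (4R)-4-benzyl-3-heptanoyloxazolidin-2-one | CCCCCCC(=O)N1[C@H](Cc2ccccc2)COC1=O
F2 | step 6 | (4R)-4-benzyl-3-[(2R)-2-chloroheptanoyl]oxazolidin-2-one | CCCCC[C@@H](Cl)C(=O)N1[C@H](Cc2ccccc2)COC1=O
F3 | step 6 | (2R)-2-chloroheptan-1-ol | CCCCC[C@@H](Cl)CO
F4 | step 7 | (3R)-3-[(tert-butyldimethylsilyl)oxy]-2-[(trimethylsilyl)oxy]dodeca-1,11-diene | C=CCCCCCCC[C@@H](O[Si](C)(C)C(C)(C)C)C(=C)O[Si](C)(C)C
F5 | step 9 | (6R,7S,10R)-10-[(tert-butyldimethylsilyl)oxy]-6-chloro-7-[(triethylsilyl)oxy]nonadec-18-en-9-one | CCCCC[C@@H](Cl)[C@@H](O[Si](CC)(CC)CC)CC(=O)[C@@H](CCCCCCCC=C)O[Si](C)(C)C(C)(C)C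
F6 | step 9 | (6R,7S,9R,10R)-10-[(tert-butyldimethylsilyl)oxy]-6-chloro-7-[(triethylsilyl)oxy]nonadec-18-en-9-ol | CCCCC[C@@H](Cl)[C@@H](O[Si](CC)(CC)CC)C[C@@H](O)[C@@H](CCCCCCCC=C)O[Si](C)(C)C(C)(C)C
F7 | step 9 | (2S,3S,5R)-5-[(1R)-1-[(tert-butyldimethylsilyl)oxy]dec-9-en-1-yl]-2-pentyl-3-[(triethylsilyl)oxy]oxolane | C=CCCCCCCC[C@@H](O[Si](C)(C)C(C)(C)C)[C@H]1C[C@H](O[Si](CC)(CC)CC)[C@H](CCCCC)O1
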